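Per substrate, I reckoned the step to the isomer of the product, with the full charge of 1.00 mM of partner, at 0.230 s⁻¹, slower than the step to tautomer at 0.29 s⁻¹.

in all of them: protic impurity 0.0100 mM; time 8.0 s
- autumn: substrate 0.50 mM; partner 2.00 equiv; everything together at the start
- winter: substrate 0.50 mM; partner 2.00 equiv (fed, over 5.0 s); all else is in the flask from the start; the feed brings no volume worth counting
- midnight: substrate 0.50 mM (fed, over 5.0 s); partner 2.00 equiv; all else is in the flask from the start; the feed brings no volume worth counting

    substrate ⇌ tautomer (K1 = 1.8, k1 = 0.29 s⁻¹)
    substrate + partner → isomer of the product (k2 = 230 M⁻¹ s⁻¹)
    partner + tautomer → target (k3 = 520 M⁻¹ s⁻¹)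
    substrate + target ⇌ idle adduct, settled at all times (K4 = 840 M⁻¹)
    partner + protic impurity → quenched reagent (k5 = 61000 M⁻¹ s⁻¹)
    tautomer → side product (k6 = 0.14 s⁻¹)

1. the best flask by amount of target, in percent of the substrate charged; "all alike" if 1.5 percentage points covers them all (autumn / winter / midnight / all alike)
2. amount of target at the end, in percent of the substrate charged, autumn
3. amount of target at the end, in percent of the substrate charged, winter
4. amount of target at the end, in percent of the substrate charged, midnight

- a species is counted by the substrate in it: one idle adduct counts as two
- amounts and yields of target count idle adduct too
- in an amount of target, one idle adduct counts as one target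
- run time (autumn): 8.0 s

- I folded that comparison into the diversion number (a selectivity factor), partner times the rate constant of its attack on substrate, over the rate constant of tautomer formation, 0.793: isomer made per substrate passed on to tautomer, the way back set aside.
- I ignored the protic impurity, since its 0.0100 mM is far less than the charge of partner.
- For autumn the number gave a long-run isomer share of 44.2 %. For winter I took partner at half the charge, which halved the number to 0.397 and gave 28.4 %.
- One number was not enough, because tautomer has a second exit: at half the charge, partner takes it at 0.260 s⁻¹, faster than the side product at 0.14 s⁻¹, but by less than at the full charge.
- Multiplying in that share, I reckoned long-run target at 43.9 % for autumn and 46.5 % for winter, so I chose winter.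
- I put midnight last: its substrate arrives on average at 2.50 s, leaving 5.50 s of the run, and its partner starts at the full charge.
- The forecast, which gave amounts at the end of the run rather than my long-run shares, chose winter, with 34.5 % for autumn, 37.2 % for winter and 28.5 % for midnight, holding that “slow partner addition lets tautomer build first, which favours target over isomer”.
- The simulation gave winter, with 34.2 % for autumn, 37.4 % for winter and 28.1 % for midnight.
- During the winter feed partner averaged 0.405 mM, a diversion number of 0.321, and at 5.00 s winter held 18.7 % isomer, 25.0 % target and 15.6 % side product. By 8.00 s winter's target had reached 37.4 % and its isomer 25.6 %, while autumn held 42.3 % isomer. A neighbour of winter with 0.12 mM of substrate, equivalents held, has at half its charge of partner a diversion number of 0.0952, lower than the 0.397 I took for winter on that footing, and ends with 9.37 % isomer and 31.2 % side product, but its target stands at 17.5 %.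

The numbers of this flask were chosen freely; the result is computed.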